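**Retrosynthetic overview**

- Feature: lactone ring C (C19–O–C6) is a γ-lactone cis-fused to ring B through C4–C5–C6 and sits beside quaternary C10 (C20 β, C1 α). This is the imprint of a 5-exo haloacetal radical cyclisation from O6 onto C5 of a ring B enone, with trans allyl trapping at C10.
- Disconnections: ring D ether bond O–C9 (trans-diaxial 5-exo opening of an 8β,9β-epoxide by the C13 hydroxyl) ⇒ C9–C11 (Negishi coupling of a C8=C9 enol triflate with a C11–C16 zinc reagent from (S)-malic acid, which carries C13 and ring E) ⇒ ring A bond C3–C4 (lactone-enolate alkylation) ⇒ C4–C5 and C1–C10 (radical cyclisation–allylation of a bromoacetal) ⇒ (R)-4-hydroxy-2-methylcyclohex-2-enone.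
- Order of ring formation: ring B is present from the start; ring C (as its acetal) closes in step 6, ring A in step 11, ring E in step 17 on the side-chain fragment, ring D in step 24.

Key step: step 6

Remarks (assumptions on the chemistry): labdane numbering is used for all intermediates. Centres that are erased later are carried as mixtures and left undefined in the SMILES (the methyl carbon of 2, C4 and the acetal carbon C19 in 7–15, C8 in 20). Compound 1 is taken as commercial (otherwise one dehydrogenation step from 1,4-dioxaspiro[4.5]decan-8-one); 6 is used as the commercial E/Z mixture.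

**Route**

Step 1
Reactants: 1 1,4-dioxaspiro[4.5]dec-6-en-8-one
Product: 2 trimethyl[(6-methyl-1,4-dioxaspiro[4.5]dec-7-en-8-yl)oxy]silane (racemic)
Conditions: Me2CuLi (1.2 equiv), TMSCl (2 equiv, present from the start), THF, −78 °C
Reagents that add atoms: lithium dimethylcuprate, [Li+].C[Cu-]C; chlorotrimethylsilane, C[Si](C)(C)Cl
Why: Gilman cuprate 1,4-addition, accelerated by TMSCl, places the future C20 methyl on the enone β-carbon (future C10) and traps the regiodefined enolate as its silyl enol ether; the new centre is racemic and is flattened again in step 2.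

Step 2
Reactants: 2 silyl enol ether
Product: 3 6-methyl-1,4-dioxaspiro[4.5]dec-6-en-8-one
Conditions: Pd(OAc)2 (1.05 equiv), MeCN, rt
Reagents that add atoms: none
Why: Saegusa–Ito oxidation (palladation of the silyl enol ether, β-hydride elimination from the methyl-bearing carbon) restores the enone with the methyl now on its β-carbon, so that the free carbonyl (future C6) and the masked one (future C9) are distinguished without any selectivity question.

Step 3
Reactants: 3 β-methyl enone ketal
Product: 4 (R)-6-methyl-1,4-dioxaspiro[4.5]dec-6-en-8-ol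
Conditions: (S)-Me-CBS oxazaborolidine [(S)-1-methyl-3,3-diphenyltetrahydro-1H,3H-pyrrolo[1,2-c][1,3,2]oxazaborole] (0.2 equiv), BH3·SMe2 (0.7 equiv), THF, −20 °C; MeOH quench, aqueous work-up
Reagents that add atoms: none
Why: Corey–Bakshi–Shibata reduction, in which the alkenyl arm acts as the large and the CH2 arm as the small substituent, should deliver hydride to one face only and set C6 as the (R)-carbinol by 1,2-reduction.

Step 4
Reactants: 4 allylic alcohol ketal
Product: 5 (R)-4-hydroxy-2-methylcyclohex-2-en-1-one
Conditions: PPTS (0.1 equiv), THF/H2O 4:1, 40 °C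
Reagents that add atoms: water, O
Why: Mild acid hydrolysis of the allylic (fast-ionising) dioxolane unveils the C9 ketone, now conjugated with the methyl-bearing C10=C5 bond, without disturbing the carbinol centre.

Step 5
Reactants: 5 (R)-4-hydroxy-2-methylcyclohex-2-en-1-one; 6 ethyl 1-propenyl ether
Product: 7 (R)-4-[(2-bromo-1-ethoxypropyl)oxy]-2-methylcyclohex-2-en-1-one (bromoacetal; acetal and CHBr centres as mixtures)
Conditions: NBS (1.2 equiv), 6 (3 equiv), CH2Cl2, −40 → 0 °C
Reagents that add atoms: N-bromosuccinimide, O=C1CCC(=O)N1Br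
Why: Ueno–Stork haloacetalisation: NBS turns the enol ether 6 into an α-bromo oxocarbenium ion that the secondary alcohol captures; the acetal and CHBr centres form as mixtures, which is harmless because C19 is later oxidised and C4 later enolised.

Step 6
Reactants: 7 bromoacetal; 8 allyltributylstannane
Product: 9 4-allyl-2-ethoxy-3,4-dimethylhexahydrobenzofuran-5(2H)-one (cis-fused; at C10 the allyl group is α and C20 is β; C4 and C19 as mixtures)
Conditions: 8 (4 equiv), AIBN (0.2 equiv, in portions), degassed benzene (0.1 M in 7), 80 °C
Reagents that add atoms: none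
Why: A tributyltin radical, released when the initiator radical adds to 8, abstracts bromine from 7; the nucleophilic secondary radical at C4 adds to the enone β-carbon C5, and the resulting electrophilic tertiary α-keto radical at C10 adds to 8, which expels Bu3Sn• and carries the chain. The closest known reaction type is the Ueno–Stork haloacetal radical cyclisation run with trapping of the product radical by an allylstannane (Keck allylation), that is Stork's cyclisation–trapping sequence. The oxolane that becomes lactone ring C closes in the 5-exo-trig mode. C5 is set by the two-atom tether from O6, which can deliver C4 only to the face of C5 syn to the C6–O bond (cis ring fusion); C10 is set by approach of the stannane to the planar radical anti to the new C4–C5 bond on the convex face of the bicycle, which leaves C20 β and the allyl group (C1–C3) α; C4 and the acetal carbon form as mixtures and are erased in steps 7 and 11. The step needs cyclisation to outrun bimolecular allylation or reduction of the first radical, which the fast 5-exo addition to an activated enone, the absence of tin hydride and a moderate stannane concentration secure, and it needs polarity matching in the trapping step, which the α-keto radical and the electron-rich allylstannane provide.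

Step 7
Reactants: 9 bicyclic acetal
Product: 11 4-allyl-3,4-dimethyltetrahydrobenzofuran-2,5(3H,4H)-dione (cis-fused keto lactone), via lactol 10 (not isolated)
Conditions: CrO3, H2SO4, H2O, acetone, 0 °C → rt (Jones reagent)
Reagents that add atoms: water, O
Why: Jones oxidation: the aqueous acid hydrolyses the ethyl acetal to the lactol and chromic acid oxidises it to the γ-lactone (ring C), while the monosubstituted alkene and the ketone are inert.

Step 8
Reactants: 11 keto lactone
Product: 12 C9 ethylene ketal of 11
Conditions: ethylene glycol, TsOH·H2O (cat.), benzene, reflux, Dean–Stark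
Reagents that add atoms: ethane-1,2-diol, OCCO
Why: Acid-catalysed dioxolane formation on the only ketone (the lactone carbonyl does not ketalise; ketones flanked by a quaternary carbon ketalise readily, as in the Wieland–Miescher series) masks C9, whose C8 enolate would otherwise out-compete the lactone enolate in step 11 and alkylate at carbon or oxygen.

Step 9
Reactants: 12 ketal lactone
Product: 14 C3 primary alcohol, via B-alkyl-9-BBN adduct 13 (not isolated)
Conditions: 9-BBN (1.5 equiv), THF, 0 °C → rt; then NaBO3·4H2O, H2O, rt
Reagents that add atoms: sodium perborate, [Na+].[O-]OB=O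
Why: Anti-Markovnikov hydroboration of the monosubstituted alkene with 9-BBN, which leaves lactone and ketal alone, followed by near-neutral perborate oxidation that spares the lactone, gives the C3 alcohol.

Step 10
Reactants: 14 primary alcohol
Product: 15 C3 primary iodide
Conditions: I2, PPh3, imidazole, CH2Cl2, 0 °C → rt
Reagents that add atoms: iodine, II
Why: Appel-type iodination (Garegg–Samuelsson conditions) converts the primary alcohol into the iodide under neutral conditions.

Step 11
Reactants: 15 iodide
Product: 17 tricyclic ketal lactone (rings A/B trans-fused; 19,6β-olide; C18 α; C9 dioxolane), via lithium lactone enolate 16 (not isolated)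
Conditions: LDA (1.2 equiv), THF/DMPU, −78 → 0 °C
Reagents that add atoms: none
Why: Intramolecular lactone-enolate alkylation (6-exo-tet, enolate exocyclic to the forming ring) makes the C3–C4 bond and closes ring A; the chain hangs from C10 and can reach only the enolate face syn to C10, which fixes C4 (C19 β, C18 α) and, because C1 and C4 are trans on ring B, gives the trans-decalin.

Step 12
Reactants: 17 tricyclic ketal lactone
Product: 18 tricyclic 9-oxo lactone
Conditions: 2 M HCl, THF, 45 °C
Reagents that add atoms: water, O
Why: Acid hydrolysis of the dioxolane returns the C9 ketone; the bridged γ-lactone, which has no enolisable hydrogen left, is stable to aqueous acid.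

Step 13
Reactants: 18 tricyclic keto lactone
Product: 20 8-methyl-9-oxo lactone (C8 epimers), via lithium ketone enolate 19 (not isolated)
Conditions: LDA (1.1 equiv), THF, −78 °C; then MeI, −78 → −20 °C
Reagents that add atoms: iodomethane, CI
Why: Ketone enolate alkylation: with C10 quaternary and the lactone α-carbon C4 quaternary, C8 is the only enolisable position, so MeI installs C17 regiospecifically; the C8 configuration does not matter because step 14 makes it trigonal.

Step 14
Reactants: 20 8-methyl ketone
Product: 22 C8=C9 enol triflate (8-methyl), via potassium enolate 21 (not isolated)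
Conditions: KHMDS (1.5 equiv), THF, −78 → 0 °C; then PhNTf2, 0 °C → rt
Reagents that add atoms: N-phenyl-bis(trifluoromethanesulfonimide), FC(F)(F)S(=O)(=O)N(c1ccccc1)S(=O)(=O)C(F)(F)F
Why: The remaining C8 hydrogen is the only α-hydrogen, so KHMDS gives the tetrasubstituted enolate, which PhNTf2 sulfonylates on oxygen to the C8=C9 enol triflate.

Step 15
Reactants: 23 (S)-malic acid
Product: 24 2-[(2S,4S)-2-tert-butyl-5-oxo-1,3-dioxolan-4-yl]acetic acid (cis)
Conditions: pivalaldehyde, TsOH·H2O (cat.), H2SO4 (cat.), pentane, reflux, Dean–Stark; recrystallisation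
Reagents that add atoms: pivalaldehyde, CC(C)(C)C=O
Why: Seebach acetalisation of the α-hydroxy acid unit with pivalaldehyde gives, under thermodynamic control and after crystallisation, the cis-dioxolanone in which the tert-butyl group stores the configuration of C13 (self-regeneration of stereocentres).

Step 16
Reactants: 24 cis-dioxolanone acid
Product: 26 2-[(2S,4S)-4-allyl-2-tert-butyl-5-oxo-1,3-dioxolan-4-yl]acetic acid, via dilithium dianion 25 (not isolated)
Conditions: LiHMDS (2.2 equiv), THF, −78 °C; then allyl bromide, −78 → −20 °C; aqueous acid work-up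
Reagents that add atoms: allyl bromide, C=CCBr
Why: Seebach alkylation: the dianion (carboxylate plus dioxolanone enolate) is allylated on the face anti to the tert-butyl group, that is with retention, which sets the quaternary C13 centre in the configuration of the target and brings in C12 and C11.

Step 17
Reactants: 26 allylated dioxolanone acid
Product: 28 (S)-4-allyl-4-hydroxydihydrofuran-2(3H)-one, via dihydroxy acid 27 (not isolated)
Conditions: LiBH4 (3 equiv), THF, 0 °C → rt; then 2 M HCl, rt
Reagents that add atoms: none
Why: LiBH4 reduces the activated dioxolanone carbonyl (future C16) but not the lithium carboxylate (future C15), the acetal falls apart, and acidification closes the γ-lactone (ring E) between the new primary hydroxyl and the acid, with C13 untouched.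

Step 18
Reactants: 28 hydroxy lactone
Product: 29 (S)-4-allyl-4-(triethylsilyloxy)dihydrofuran-2(3H)-one
Conditions: TESOTf, 2,6-lutidine, CH2Cl2, −78 → 0 °C
Reagents that add atoms: triethylsilyl trifluoromethanesulfonate, CC[Si](CC)(CC)OS(=O)(=O)C(F)(F)F
Why: Silylation of the hindered tertiary alcohol with the silyl triflate and a hindered pyridine base protects O13 for the organozinc and halohydrin steps.

Step 19
Reactants: 29 silyl ether
Product: 31 (S)-4-(2-hydroxyethyl)-4-(triethylsilyloxy)dihydrofuran-2(3H)-one, via ozonide 30 (not isolated)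
Conditions: O3, CH2Cl2, −78 °C; then NaBH4, MeOH, −78 → 0 °C
Reagents that add atoms: ozone, [O-][O+]=O
Why: Ozonolysis with reductive (NaBH4) work-up excises the terminal carbon and leaves the two-carbon arm C12–C11 as a primary alcohol; the γ-lactone survives brief cold borohydride.

Step 20
Reactants: 31 primary alcohol
Product: 32 (R)-4-(2-iodoethyl)-4-(triethylsilyloxy)dihydrofuran-2(3H)-one
Conditions: I2, PPh3, imidazole, CH2Cl2, 0 °C
Reagents that add atoms: iodine, II
Why: Appel-type iodination of the primary alcohol under neutral conditions gives the C11 iodide.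

Step 21
Reactants: 22 enol triflate; 32 iodide (1.8 equiv)
Product: 34 coupled C8=C9 alkene (8-methyl; side chain C11–C16 with 13-OTES and 15,16-olide), via alkylzinc iodide 33 (not isolated)
Conditions: Zn dust (activated), LiCl, THF, 40 °C; then 22, Pd(OAc)2 (5 mol%), SPhos (2-dicyclohexylphosphino-2′,6′-dimethoxybiphenyl, 10 mol%), THF/NMP, 60 °C
Reagents that add atoms: none
Why: Negishi coupling: LiCl-assisted zinc insertion gives a lactone-tolerant primary alkylzinc iodide, and the palladium/SPhos catalyst (zerovalent palladium formed in the flask), chosen for hindered partners, joins C11 to the C9 enol triflate carbon with the C8=C9 bond kept in place.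

Step 22
Reactants: 34 coupled alkene
Product: 35 9α-bromo-8β-hydroxy compound (8α-methyl; 13-OTES)
Conditions: NBS (1.2 equiv), acetone/H2O 5:1, 0 °C, dark
Reagents that add atoms: N-bromosuccinimide, O=C1CCC(=O)N1Br; water, O
Why: Bromohydrin formation under Fürst–Plattner control, the precedent being 9(11)-ene steroids that give 9α-bromo-11β-ols: bromine adds to the open α face (anti to C20 and to the axial lactone oxygen on C6) and water opens the bromonium ion trans-diaxially at C8, which sets 8β-OH/8α-CH3 and 9α-Br, the route chosen because a peracid would epoxidise the α face, the wrong one for step 24.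

Step 23
Reactants: 35 bromohydrin
Product: 36 8β,9β-epoxide (13-OTES)
Conditions: K2CO3 (powdered), MeCN, 40 °C
Reagents that add atoms: none
Why: Intramolecular Williamson reaction: the 8β-oxygen is anti-periplanar to the axial 9α-bromide and displaces it with inversion, giving the 8β,9β-epoxide that direct epoxidation would not provide.

Step 24
Reactants: 36 epoxide
Product: 38 CNP0538626.1 (8β-hydroxy-9α,13-epoxylabdane-19,6β:15,16-diolide of the given configuration), via hydroxy epoxide 37 (not isolated)
Conditions: CSA (0.3 equiv), CH2Cl2/MeOH 5:1, 0 °C → rt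
Reagents that add atoms: none
Why: Acid methanolysis of the silyl ether followed by acid-catalysed 5-exo epoxide opening (trans-diaxial, as in the 9β,11β-epoxide to 9α-fluoro-11β-ol conversion of steroid chemistry): the C13 hydroxyl attacks C9 anti to the epoxide oxygen, that is from the α face with inversion, closing ether ring D with 9α-O and leaving the 8β-hydroxyl, while C13 keeps its configuration.

**Compound list**

1 | 1,4-dioxaspiro[4.5]dec-6-en-8-one | O=C1C=CC2(CC1)OCCO2 | starting material
2 | trimethyl[(6-methyl-1,4-dioxaspiro[4.5]dec-7-en-8-yl)oxy]silane (racemic) | CC1C=C(O[Si](C)(C)C)CCC12OCCO2 | intermediate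
3 | 6-methyl-1,4-dioxaspiro[4.5]dec-6-en-8-one | CC1=CC(=O)CCC12OCCO2 | intermediate
4 | (R)-6-methyl-1,4-dioxaspiro[4.5]dec-6-en-8-ol | O[C@@H]1CCC2(OCCO2)C(C)=C1 | intermediate
5 | (R)-4-hydroxy-2-methylcyclohex-2-en-1-one | O[C@@H]1CCC(=O)C(C)=C1 | intermediate
6 | ethyl 1-propenyl ether (E/Z mixture) | CCOC=CC | starting material
7 | (R)-4-[(2-bromo-1-ethoxypropyl)oxy]-2-methylcyclohex-2-en-1-one (acetal and CHBr centres mixed) | CCOC(C(C)Br)O[C@@H]1CCC(=O)C(C)=C1 | intermediate
8 | allyltributylstannane | C=CC[Sn](CCCC)(CCCC)CCCC | starting material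
9 | 4-allyl-2-ethoxy-3,4-dimethylhexahydrobenzofuran-5(2H)-one (cis-fused; allyl α, C20 β; C4 and C19 mixed) | O=C1CC[C@H]2OC(OCC)C(C)[C@H]2[C@]1(C)CC=C | intermediate
10 | lactol of 9 (2-hydroxy in place of 2-ethoxy) | O=C1CC[C@H]2OC(O)C(C)[C@H]2[C@]1(C)CC=C | intermediate (not isolated)
11 | 4-allyl-3,4-dimethyltetrahydrobenzofuran-2,5(3H,4H)-dione (cis-fused keto lactone; C4 mixed) | O=C1CC[C@H]2OC(=O)C(C)[C@H]2[C@]1(C)CC=C | intermediate
12 | C9 ethylene ketal of 11 | O1CCOC12CC[C@H]3OC(=O)C(C)[C@H]3[C@]2(C)CC=C | intermediate
13 | B-(3-substituted propyl)-9-BBN adduct of 12 | O1CCOC12CC[C@H]3OC(=O)C(C)[C@H]3[C@]2(C)CCCB4C5CCCC4CCC5 | intermediate (not isolated)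
14 | C3 primary alcohol (3-hydroxypropyl on C10) | O1CCOC12CC[C@H]3OC(=O)C(C)[C@H]3[C@]2(C)CCCO | intermediate
15 | C3 primary iodide (3-iodopropyl on C10) | O1CCOC12CC[C@H]3OC(=O)C(C)[C@H]3[C@]2(C)CCCI | intermediate
16 | lithium enolate of lactone 15 (C4=C19) | O1CCOC12CC[C@H]3OC(O[Li])=C(C)[C@H]3[C@]2(C)CCCI | intermediate (not isolated)
17 | tricyclic ketal lactone (rings A/B trans; 5α-H; 10β-CH3; 4α-CH3; 19,6β-olide; C9 dioxolane) | O1CCOC12CC[C@H]3OC(=O)[C@@]4(C)CCC[C@@]2(C)[C@@H]34 | intermediate
18 | tricyclic 9-oxo lactone (same stereochemistry as 17) | O=C1CC[C@H]2OC(=O)[C@@]3(C)CCC[C@@]1(C)[C@@H]23 | intermediate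
19 | lithium C8=C9 enolate of 18 | [Li]OC1=CC[C@H]2OC(=O)[C@@]3(C)CCC[C@@]1(C)[C@@H]23 | intermediate (not isolated)
20 | 8-methyl-9-oxo lactone (C8 epimers) | CC1C[C@H]2OC(=O)[C@@]3(C)CCC[C@@](C)([C@@H]23)C1=O | intermediate
21 | potassium C8=C9 enolate of 20 | CC=1C[C@H]2OC(=O)[C@@]3(C)CCC[C@@](C)([C@@H]23)C=1O[K] | intermediate (not isolated)
22 | 8-methyl C8=C9 enol triflate | CC=1C[C@H]2OC(=O)[C@@]3(C)CCC[C@@](C)([C@@H]23)C=1OS(=O)(=O)C(F)(F)F | intermediate
23 | (S)-malic acid | OC(=O)C[C@H](O)C(=O)O | starting material
24 | 2-[(2S,4S)-2-tert-butyl-5-oxo-1,3-dioxolan-4-yl]acetic acid | OC(=O)C[C@H]1C(=O)O[C@@H](C(C)(C)C)O1 | intermediate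
25 | dilithium dianion of 24 (carboxylate and ring enolate) | [Li]OC(=O)CC1=C(O[Li])O[C@@H](C(C)(C)C)O1 | intermediate (not isolated)
26 | 2-[(2S,4S)-4-allyl-2-tert-butyl-5-oxo-1,3-dioxolan-4-yl]acetic acid | OC(=O)C[C@@]1(CC=C)C(=O)O[C@@H](C(C)(C)C)O1 | intermediate
27 | (S)-3-hydroxy-3-(hydroxymethyl)hex-5-enoic acid | C=CC[C@](CC(=O)O)(CO)O | intermediate (not isolated)
28 | (S)-4-allyl-4-hydroxydihydrofuran-2(3H)-one | C=CC[C@]1(COC(=O)C1)O | intermediate
29 | (S)-4-allyl-4-(triethylsilyloxy)dihydrofuran-2(3H)-one | C=CC[C@]1(COC(=O)C1)O[Si](CC)(CC)CC | intermediate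
30 | ozonide (1,2,4-trioxolane) of 29 | O1OC(C[C@]2(COC(=O)C2)O[Si](CC)(CC)CC)OC1 | intermediate (not isolated)
31 | (S)-4-(2-hydroxyethyl)-4-(triethylsilyloxy)dihydrofuran-2(3H)-one | OCC[C@]1(COC(=O)C1)O[Si](CC)(CC)CC | intermediate
32 | (R)-4-(2-iodoethyl)-4-(triethylsilyloxy)dihydrofuran-2(3H)-one | ICC[C@]1(COC(=O)C1)O[Si](CC)(CC)CC | intermediate
33 | alkylzinc iodide from 32 | I[Zn]CC[C@]1(COC(=O)C1)O[Si](CC)(CC)CC | intermediate (not isolated)
34 | coupled C8=C9 alkene (13-OTES; 19,6β- and 15,16-olides) | CC=1C[C@H]2OC(=O)[C@@]3(C)CCC[C@@](C)([C@@H]23)C=1CC[C@]1(COC(=O)C1)O[Si](CC)(CC)CC | intermediate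
35 | 9α-bromo-8β-hydroxy compound (8α-CH3; 13-OTES) | C[C@]1(O)C[C@H]2OC(=O)[C@@]3(C)CCC[C@@](C)([C@@H]23)[C@@]1(Br)CC[C@]1(COC(=O)C1)O[Si](CC)(CC)CC | intermediate
36 | 8β,9β-epoxide (13-OTES) | C[C@]12C[C@H]3OC(=O)[C@@]4(C)CCC[C@@](C)([C@@H]34)[C@]1(O2)CC[C@]1(COC(=O)C1)O[Si](CC)(CC)CC | intermediate
37 | 8β,9β-epoxide with free 13-OH | C[C@]12C[C@H]3OC(=O)[C@@]4(C)CCC[C@@](C)([C@@H]34)[C@]1(O2)CC[C@]1(COC(=O)C1)O | intermediate (not isolated)
38 | CNP0538626.1 | C[C@]1(O)C[C@H]2OC(=O)[C@@]3(C)CCC[C@@](C)([C@@H]23)[C@@]12CC[C@]1(COC(=O)C1)O2 | target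

**Step count and risks**

Total steps: 24. Longest linear sequence: 18 steps (steps 1–14 and 21–24); the side-chain fragment takes steps 15–20.

Steps most likely to fail:

1. Step 6. The tertiary α-keto radical at C10 may be quenched (hydrogen abstraction, disproportionation) faster than it adds to the stannane, or the first radical may be allylated before it cyclises. The fallback divides the cascade. It sets out from 7: reductive Ueno–Stork cyclisation (Bu3SnH, AIBN, benzene, 80 °C) should give the cis-fused bicyclic ketone with hydrogen on C10, F1; TMSCl and Et3N in DMF at 80 °C should convert it into the more substituted C9=C10 trimethylsilyl enol ether F2; MeLi in THF followed by allyl bromide and HMPA should alkylate the regiodefined lithium enolate on the face anti to the C4–C5 bond, which comes back to the route at 9.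

2. Step 21. Transmetalation and reductive elimination at the tetrasubstituted alkenyl–palladium centre, flanked by quaternary C10 and the C8 methyl, may be too slow, so that the triflate is reduced or hydrolysed and the zinc reagent is lost to protonation or homocoupling. The fallback replaces the cross-coupling by a carbonyl addition. It sets out from 29 and 22: ozonolysis of 29 with PPh3 work-up should give the side-chain aldehyde F3; Nozaki–Hiyama–Kishi coupling of 22 with F3 (CrCl2, NiCl2 cat., DMF) should give the C11 allylic alcohol F4, the small alkenylchromium species tolerating the hindrance and ignoring both lactones; thiocarbonyl diimidazole should give the imidazolyl thionocarbonate F5; Barton–McCombie deoxygenation (Bu3SnH, AIBN, toluene, 100 °C) should then deliver hydrogen to the less hindered C11 end of the allyl radical, keep the tetrasubstituted C8=C9 bond and come back to the route at 34.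

3. Step 22. Water has to attack C8 on the β face between C20 and the lactone oxygen on C6; if this is too slow, proton loss from the bromonium ion (allylic bromide formation) or opening at the wrong carbon may take over. The fallback builds the ether through a C9 cation and sets the C8 carbinol last. It sets out from 34: mCPBA should epoxidise the open α face to the 8α,9α-epoxide F6; diethylaluminium 2,2,6,6-tetramethylpiperidide (Et2Al(TMP)) should isomerise it by removal of a C17 proton to the 9α-hydroxy-8(17)-ene F7; CSA in CH2Cl2/MeOH should cleave the silyl ether, ionise the tertiary allylic alcohol and close the spiro ether at C9 under equilibrating conditions (axial C9–O, equatorial C11) to the 9α,13-epoxy-8(17)-ene F8; ozonolysis with Me2S work-up should give the C8 ketone F9; MeMgBr with CeCl3 at −78 °C, selective for the ketone over both lactones, should add from the open α face (8α-CH3, 8β-OH) and come back to the route at 38.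

**Further compounds**

F1 | step 6 | 2-ethoxy-3,4-dimethylhexahydrobenzofuran-5(2H)-one (cis-fused; C10–H) | O=C1CC[C@H]2OC(OCC)C(C)[C@H]2C1C
F2 | step 6 | C9=C10 trimethylsilyl enol ether of F1 | C[Si](C)(C)OC=1CC[C@H]2OC(OCC)C(C)[C@H]2C=1C
F3 | step 21 | (S)-2-[5-oxo-3-(triethylsilyloxy)tetrahydrofuran-3-yl]acetaldehyde | O=CC[C@]1(COC(=O)C1)O[Si](CC)(CC)CC
F4 | step 21 | C11 allylic alcohol (11-hydroxy derivative of 34; C11 epimers) | CC=1C[C@H]2OC(=O)[C@@]3(C)CCC[C@@](C)([C@@H]23)C=1C(O)C[C@]1(COC(=O)C1)O[Si](CC)(CC)CC
F5 | step 21 | O-(imidazol-1-ylthiocarbonyl) derivative of F4 | CC=1C[C@H]2OC(=O)[C@@]3(C)CCC[C@@](C)([C@@H]23)C=1C(OC(=S)n1ccnc1)C[C@]1(COC(=O)C1)O[Si](CC)(CC)CC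
F6 | step 22 | 8α,9α-epoxide of 34 | C[C@@]12C[C@H]3OC(=O)[C@@]4(C)CCC[C@@](C)([C@@H]34)[C@@]1(O2)CC[C@]1(COC(=O)C1)O[Si](CC)(CC)CC
F7 | step 22 | 9α-hydroxy-8(17)-ene (13-OTES) | C=C1C[C@H]2OC(=O)[C@@]3(C)CCC[C@@](C)([C@@H]23)[C@@]1(O)CC[C@]1(COC(=O)C1)O[Si](CC)(CC)CC
F8 | step 22 | 9α,13-epoxy-8(17)-ene-19,6β:15,16-diolide | C=C1C[C@H]2OC(=O)[C@@]3(C)CCC[C@@](C)([C@@H]23)[C@@]12CC[C@]1(COC(=O)C1)O2
F9 | step 22 | 8-oxo-17-nor-9α,13-epoxy-19,6β:15,16-diolide | O=C1C[C@H]2OC(=O)[C@@]3(C)CCC[C@@](C)([C@@H]23)[C@@]12CC[C@]1(COC(=O)C1)O2
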